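All runs were generated by integration from invented constants, noise included.

**The question.** You asked for a quick number on grey, and your hunch is that it stops where its reagent ends. We agree on the direction, so we count how far along that road it gets.

| flask | starting material | reagent | catalyst | time |
|---|---|---|---|---|
| ochre | 1.00 M | 1.00 M | 0.0200 M |  |
| amber | 3.00 M | 1.00 M | 0.0200 M |  |
| grey | 1.00 M | 0.330 M | 0.0400 M | 180 min |

- ochre run (time / min: [target] / M): 7.2: 0.117; 11: 0.145; 18: 0.227; 29: 0.323; 45: 0.427; 72: 0.544; 110: 0.649; 180: 0.743
- amber run (time / min: [target] / M): 7.2: 0.290; 11: 0.397; 18: 0.547; 29: 0.708; 45: 0.829; 72: 0.941; 110: 0.990; 180: 1.000

(standard deviation of a reading: 0.005 M)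

1. the exponent of [starting material] in the starting rate at the charge of the ochre run (at the point where two percent of the starting material have become target) (one fixed amount of target, the same in the runs compared)
2. target in the grey run at 180 min, as a share of the starting material charged

- Overall: starting material + reagent -> target, with catalyst as catalyst.
- Constant volume, constant temperature.
- "The second partner" is reagent.
- An order is taken over about fifteen percent of the charge, up and down.

**One constant.** Ochre has equal charges, so the fraction turned over the fraction left grows as a constant times charge times time. Its reading at 29 min gives 0.0165 /M/min.

**Counting lifetimes.** With unequal charges we count lifetimes: that constant times the excess of starting material over reagent times the time. Each lifetime divides the ratio of reagent fraction left to starting-material fraction left by e. Amber at 72 min has 2.37 lifetimes, so 6.44% of its reagent charge should remain. The reading gives 5.90%, with a scatter of 0.500%. The ochre constant thus serves amber's tripled charge, and we take first order in starting material.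

**Grey reckoned.** Reagent is the limiting reagent, at 33.0% of the starting material charge, which is your ceiling. Ochre and amber share one catalyst charge, so we assume the constant scales with catalyst, by a factor of 2.00. That gives 3.97 as grey's count of reagent lifetimes at the asked time. Then 1.27% of the reagent charge remains, and target reaches 32.6% of the starting material.

**The flask.** The forecast gave an exponent of 1 and 32.5% for grey, noting that “The catalyst order is untested”. The flask gives 1.0 and 32.0%.

    catalyst + starting material + reagent → target + catalyst (0.4596 /M²/min)
    starting material + reagent → target (0.007260 /M/min)

**Spare route.** Apparent order in catalyst is 0.56, against 1.0 with the uncatalysed conversion taken away, because that conversion of starting material and reagent runs beside the catalysed one. So grey's constant stands above ochre's by a factor of 1.56, and grey has 3.09 lifetimes, fewer than our 3.97. Reagent left in grey is 3.09% of its charge, not 1.27%, and target stands at 32.0% of the starting material.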